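**Retrosynthetic overview**

1. The target comes from its C6 alcohol by chlorination with inversion; the ten-membered ring is closed last, at C5–C6, by Nozaki–Hiyama–Kishi addition of a 2-iodo-1,3-diene to a C6 aldehyde.
2. The γ-lactone (O7–C19) comes from a C7–C8 epoxide opened by the C19 ester; the epoxide is delivered by the C9 hydroxyl. C8–C9 comes from an alkenyl bromide and a C9 aldehyde, with C9 then reset by enone reduction.
3. C2–C3 comes from an acetylide opening a bridged C2/O13 lactone, whose closure with inversion also corrects C13; ynone transfer hydrogenation sets C2.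
4. The cyclohexane (C1, C10–C14) comes from an ester-enolate Claisen ring contraction of an eight-membered lactone (ring O–C2–C1–C14–C13–C12–C11–C20). Enabling feature: carboxyl-level C2 on quaternary C1, C10–H and the exocyclic C11=C20 methylene form a γ,δ-unsaturated acid array C2–C1–C10–C11=C20, so tying O–C20 to C2 through C14–C13–C12 delivers the ring, C1, C10 and the methylene in one shift.
5. The lactone comes from but-2-yne-1,4-diol (C9, C10, C11, C20), (R)-epichlorohydrin (C12–C14) and propanoic acid (C1, C2, C15). Ring order: eight-membered lactone, cyclohexane by contraction, γ-lactone, ten-membered ring.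

Key step: step 8

Remark: briarane numbering is used throughout (C1–C10 ten-membered ring, C1 and C10–C14 six-membered ring, C15 methyl on C1, C16 methylene on C5, C17 on C8 bearing methyl C18 and carboxyl C19, C20 methylene on C11); (tert-butyldiphenylsilyloxy)acetaldehyde and (1-bromoethenyl)trimethylsilane are assumed to be purchasable.

**Route**

Step 1
Reactants: 1 but-2-yne-1,4-diol
Product: 2 4-[(4-methoxybenzyl)oxy]but-2-yn-1-ol
Conditions: NaH (1 equiv), 4-methoxybenzyl chloride, Bu4NI (cat.), THF, 0 °C to rt, diol in excess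
Reagents that add atoms: 4-methoxybenzyl chloride COc1ccc(CCl)cc1
Why: Williamson mono-etherification of a symmetric diol, with excess diol keeping bis-alkylation low; no stereocentre is formed.

Step 2
Reactants: 2 4-[(4-methoxybenzyl)oxy]but-2-yn-1-ol
Product: 3 (Z)-3-iodo-4-[(4-methoxybenzyl)oxy]but-2-en-1-ol
Conditions: NaAlH2(OCH2CH2OMe)2, THF, 0 °C; then I2, THF, −78 °C
Reagents that add atoms: iodine II
Why: hydroxyl-directed trans-hydroalumination puts aluminium on the alkyne carbon remote from the free hydroxyl, and iodinolysis with retention gives the (Z)-iodoalkene that fixes the later C10=C11 geometry.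

Step 3
Reactants: 3 (Z)-3-iodo-4-[(4-methoxybenzyl)oxy]but-2-en-1-ol
Product: 4 (Z)-tert-butyl({3-iodo-4-[(4-methoxybenzyl)oxy]but-2-en-1-yl}oxy)diphenylsilane
Conditions: t-BuPh2SiCl, imidazole, DMF, rt
Reagents that add atoms: tert-butyl(chloro)diphenylsilane CC(C)(C)[Si](Cl)(c1ccccc1)c1ccccc1
Why: silyl ether formation on the primary allylic alcohol protects the future C9 oxygen.

Step 4
Reactants: 4 (Z)-tert-butyl({3-iodo-4-[(4-methoxybenzyl)oxy]but-2-en-1-yl}oxy)diphenylsilane; 5 (R)-epichlorohydrin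
Product: 8 tert-butyl{[(2E)-3-{[(4-methoxybenzyl)oxy]methyl}-4-[(2R)-oxiran-2-yl]but-2-en-1-yl]oxy}diphenylsilane, via alkenyllithium 6 (not isolated), via chlorohydrin 7 (not isolated)
Conditions: t-BuLi (2.1 equiv), Et2O, −78 °C; then BF3·OEt2, 5, −78 °C; then NaOH (aq), MeOH, rt
Reagents that add atoms: none
Why: iodine–lithium exchange retains the alkene geometry, BF3-promoted epoxide opening by the alkenyllithium occurs at the CH2 terminus so the stereocentre of 5 (future C13) is untouched, and Williamson closure of the chlorohydrin gives the new terminal epoxide.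

Step 5
Reactants: 8 tert-butyl{[(2E)-3-{[(4-methoxybenzyl)oxy]methyl}-4-[(2R)-oxiran-2-yl]but-2-en-1-yl]oxy}diphenylsilane; 9 propanoic acid
Product: 12 (4S,6E)-8-[(tert-butyldiphenylsilyl)oxy]-6-{[(4-methoxybenzyl)oxy]methyl}-2-methyl-4-[(triethylsilyl)oxy]oct-6-enoic acid (C2 epimers), via dilithium hydroxy carboxylate 10 (not isolated), via bis(triethylsilyl) derivative 11 (not isolated)
Conditions: LiN(iPr)2 (2.2 equiv), THF, 0 °C, then 8, 45 °C; then Et3SiCl (3 equiv), 0 °C; K2CO3, MeOH/H2O work-up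
Reagents that add atoms: chlorotriethylsilane CC[Si](Cl)(CC)CC
Why: the carboxylic acid dianion opens the terminal epoxide at CH2 (SN2, C1–C14 bond), and silylation of alkoxide and carboxylate in the same flask followed by hydrolysis of the labile silyl ester prevents γ-lactone formation; C1 is left unselective because it becomes planar in step 8.

Step 6
Reactants: 12 (4S,6E)-8-[(tert-butyldiphenylsilyl)oxy]-6-{[(4-methoxybenzyl)oxy]methyl}-2-methyl-4-[(triethylsilyl)oxy]oct-6-enoic acid (C2 epimers)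
Product: 13 (4S,6E)-8-[(tert-butyldiphenylsilyl)oxy]-6-(hydroxymethyl)-2-methyl-4-[(triethylsilyl)oxy]oct-6-enoic acid (C2 epimers)
Conditions: DDQ, CH2Cl2/pH 7 buffer, 0 °C
Reagents that add atoms: none
Why: oxidative cleavage of the 4-methoxybenzyl ether by DDQ frees the C20 hydroxyl and leaves the silyl ethers and the acid untouched.

Step 7
Reactants: 13 (4S,6E)-8-[(tert-butyldiphenylsilyl)oxy]-6-(hydroxymethyl)-2-methyl-4-[(triethylsilyl)oxy]oct-6-enoic acid (C2 epimers)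
Product: 14 (5S,7E)-7-{2-[(tert-butyldiphenylsilyl)oxy]ethylidene}-3-methyl-5-[(triethylsilyl)oxy]oxocan-2-one (C3 epimers)
Conditions: 2-methyl-6-nitrobenzoic anhydride, DMAP, Et3N, CH2Cl2, rt, slow addition at high dilution
Reagents that add atoms: none
Why: Shiina lactonisation through the mixed anhydride closes the eight-membered lactone under high dilution, helped by the trigonal C11 and the ring substituents.

Step 8
Reactants: 14 (5S,7E)-7-{2-[(tert-butyldiphenylsilyl)oxy]ethylidene}-3-methyl-5-[(triethylsilyl)oxy]oxocan-2-one (C3 epimers)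
Product: 17 (1S,2S,5R)-2-{[(tert-butyldiphenylsilyl)oxy]methyl}-5-hydroxy-1-methyl-3-methylidenecyclohexane-1-carboxylic acid, via silyl ketene acetal 15 (not isolated), via trimethylsilyl ester 16 (not isolated)
Conditions: LiN(iPr)2, Me3SiCl, Et3N, THF, −78 °C; then 65 °C; then 1 M HCl, THF/MeOH, rt
Reagents that add atoms: none
Why: Proposed new method: deprotonation at C1 and O-silylation give the ring-constrained silyl ketene acetal 15 (ring oxygen and C14 cis on C1=C2), whose C1 terminus bonds to C10 of the exocyclic allyl unit C10=C11–C20–O while the C20–O bond breaks, a [3,3] ester-enolate Claisen shift that turns the ring O–C2–C1–C14–C13–C12–C11–C20 into the carbocycle C1–C14–C13–C12–C11–C10, leaving C20 as the exocyclic methylene and C2 as the carboxyl carbon. The closest known reaction type is the Ireland–Claisen ring contraction of medium and large lactones with an endocyclic allylic alkene; here the alkene is exocyclic to the lactone, so the ring shrinks by two atoms, and the argument for feasibility is that the chair pericyclic array and the forming chair cyclohexane share C1, C10 and C11 in a strain-free bicyclo[3.3.1]nonane-like transition state. The six-membered ring closes in a 6-endo-trig sense (C1 onto C10 of the C10=C11 bond), driven by formation of the C=O bond and release of medium-ring strain. C1 (quaternary) and C10 are set together: the ring fixes the enolate geometry, the (E)-alkene places the C9 substituent equatorial in the chair pericyclic array, and this pairing puts methyl C15 cis to C9. The absolute sense comes from C13, whose silyloxy group takes the equatorial site of the forming chair away from the O–C20 bridge and so ends cis to the C1 methyl and trans to the carboxyl. The step needs chair over boat and one face over the other, secured by the bicyclic transition-state shape and the C13 substituent; the acid work-up removes the trimethylsilyl ester and the triethylsilyl ether while the tert-butyldiphenylsilyl ether stays.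

Step 9
Reactants: 17 (1S,2S,5R)-2-{[(tert-butyldiphenylsilyl)oxy]methyl}-5-hydroxy-1-methyl-3-methylidenecyclohexane-1-carboxylic acid
Product: 18 (1S,2S,5S)-2-{[(tert-butyldiphenylsilyl)oxy]methyl}-1-methyl-3-methylidene-6-oxabicyclo[3.2.1]octan-7-one
Conditions: PPh3, diisopropyl azodicarboxylate, THF, 0 °C to rt
Reagents that add atoms: none
Why: Mitsunobu lactonisation, in which the C1 carboxylate displaces the activated C13 oxygen from the opposite face (SN2), inverts C13 to the configuration of the target and stores C2 and O13 as a bridged γ-lactone.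

Step 10
Reactants: 19 (1-bromoethenyl)trimethylsilane; 20 ethynyltrimethylsilane
Product: 21 trimethyl[3-(trimethylsilyl)but-3-en-1-yn-1-yl]silane
Conditions: Pd(PPh3)2Cl2 (cat.), CuI (cat.), Et3N, rt
Reagents that add atoms: none
Why: Sonogashira coupling of the alkenyl bromide with the terminal alkyne assembles C3, C4, C5 and C16.

Step 11
Reactants: 21 trimethyl[3-(trimethylsilyl)but-3-en-1-yn-1-yl]silane; 18 (1S,2S,5S)-2-{[(tert-butyldiphenylsilyl)oxy]methyl}-1-methyl-3-methylidene-6-oxabicyclo[3.2.1]octan-7-one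
Product: 23 1-[(1S,2S,5S)-2-{[(tert-butyldiphenylsilyl)oxy]methyl}-5-hydroxy-1-methyl-3-methylidenecyclohexyl]-4-(trimethylsilyl)pent-4-en-2-yn-1-one, via lithium acetylide 22 (not isolated)
Conditions: MeLi (1.0 equiv), THF, 0 °C; then 18, −78 to −30 °C; NH4Cl (aq)
Reagents that add atoms: none
Why: methyllithium cleaves only the alkynyl C–Si bond, and the resulting lithium acetylide adds once to the lactone carbonyl (acyl substitution, the tetrahedral alkoxide collapsing on work-up), which forms the C2–C3 bond and frees the C13 hydroxyl.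

Step 12
Reactants: 23 1-[(1S,2S,5S)-2-{[(tert-butyldiphenylsilyl)oxy]methyl}-5-hydroxy-1-methyl-3-methylidenecyclohexyl]-4-(trimethylsilyl)pent-4-en-2-yn-1-one
Product: 24 (1R)-1-[(1S,2S,5S)-2-{[(tert-butyldiphenylsilyl)oxy]methyl}-5-hydroxy-1-methyl-3-methylidenecyclohexyl]-4-(trimethylsilyl)pent-4-en-2-yn-1-ol
Conditions: RuCl[(R,R)-TsDPEN](p-cymene) (cat.), propan-2-ol, rt
Reagents that add atoms: none
Why: Noyori asymmetric transfer hydrogenation of an alkynyl ketone, in which the catalyst distinguishes the alkynyl from the tertiary alkyl substituent and sets C2 by reagent control.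

Step 13
Reactants: 24 (1R)-1-[(1S,2S,5S)-2-{[(tert-butyldiphenylsilyl)oxy]methyl}-5-hydroxy-1-methyl-3-methylidenecyclohexyl]-4-(trimethylsilyl)pent-4-en-2-yn-1-ol
Product: 25 (1R)-1-[(1S,2S,5S)-5-acetoxy-2-{[(tert-butyldiphenylsilyl)oxy]methyl}-1-methyl-3-methylidenecyclohexyl]-4-(trimethylsilyl)pent-4-en-2-yn-1-yl acetate
Conditions: Ac2O, DMAP, pyridine, rt
Reagents that add atoms: acetic anhydride CC(=O)OC(C)=O
Why: DMAP-catalysed acetylation installs the C2 and C13 acetates of the target, which then serve as their own protecting groups.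

Step 14
Reactants: 25 (1R)-1-[(1S,2S,5S)-5-acetoxy-2-{[(tert-butyldiphenylsilyl)oxy]methyl}-1-methyl-3-methylidenecyclohexyl]-4-(trimethylsilyl)pent-4-en-2-yn-1-yl acetate
Product: 26 (1R)-1-[(1S,2S,5S)-5-acetoxy-2-(hydroxymethyl)-1-methyl-3-methylidenecyclohexyl]-4-(trimethylsilyl)pent-4-en-2-yn-1-yl acetate
Conditions: HF·pyridine, pyridine, THF, 0 °C to rt
Reagents that add atoms: none
Why: fluoride cleavage of the primary silyl ether; the acetates and the alkenylsilane survive buffered HF·pyridine.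

Step 15
Reactants: 26 (1R)-1-[(1S,2S,5S)-5-acetoxy-2-(hydroxymethyl)-1-methyl-3-methylidenecyclohexyl]-4-(trimethylsilyl)pent-4-en-2-yn-1-yl acetate
Product: 27 (1R)-1-[(1S,2S,5S)-5-acetoxy-2-formyl-1-methyl-3-methylidenecyclohexyl]-4-(trimethylsilyl)pent-4-en-2-yn-1-yl acetate
Conditions: Dess–Martin periodinane, NaHCO3, CH2Cl2, 0 °C
Reagents that add atoms: none
Why: Dess–Martin oxidation under buffered, non-basic conditions gives the C9 aldehyde without epimerising C10 or moving the C11=C20 bond.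

Step 16
Reactants: 28 (tert-butyldiphenylsilyloxy)acetaldehyde
Product: 29 tert-butyl[(3,3-dibromoprop-2-en-1-yl)oxy]diphenylsilane
Conditions: CBr4, PPh3, CH2Cl2, 0 °C
Reagents that add atoms: carbon tetrabromide BrC(Br)(Br)Br
Why: Corey–Fuchs dibromo-olefination of the aldehyde supplies C8 as a 1,1-dibromoalkene.

Step 17
Reactants: 30 tert-butyl 2-bromopropanoate (racemic); 29 tert-butyl[(3,3-dibromoprop-2-en-1-yl)oxy]diphenylsilane
Product: 32 tert-butyl (3Z)-3-bromo-5-[(tert-butyldiphenylsilyl)oxy]-2-methylpent-3-enoate (racemic), via zinc enolate 31 (not isolated)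
Conditions: Zn (activated), THF, rt; then 29, PdCl2(DPEphos) (cat.), THF, rt
Reagents that add atoms: none
Why: zinc insertion gives the Reformatsky reagent, and palladium-catalysed Negishi-type coupling takes place at the bromine trans to the CH2O chain (the less hindered C–Br bond), leaving the (Z)-bromide; C17 is formed racemic and is corrected in step 24.

Step 18
Reactants: 27 (1R)-1-[(1S,2S,5S)-5-acetoxy-2-formyl-1-methyl-3-methylidenecyclohexyl]-4-(trimethylsilyl)pent-4-en-2-yn-1-yl acetate; 32 tert-butyl (3Z)-3-bromo-5-[(tert-butyldiphenylsilyl)oxy]-2-methylpent-3-enoate (racemic)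
Product: 33 tert-butyl (1S,2R,7Z,10S,13S)-2,13-diacetoxy-6-[(tert-butyldiphenylsilyl)oxy]-9-hydroxy-5-(trimethylsilyl)-5,6-secobriara-5(16),7,11(20)-trien-3-yn-19-oate (C9 and C17 epimers)
Conditions: CrCl2 (excess), NiCl2 (cat.), DMSO, rt
Reagents that add atoms: none
Why: Nozaki–Hiyama–Kishi coupling, in which nickel-catalysed activation of the C–Br bond and transfer to chromium retain the alkene geometry and the alkenylchromium adds only to the aldehyde in the presence of the esters; C9 is not controlled here because it is erased in step 19.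

Step 19
Reactants: 33 tert-butyl (1S,2R,7Z,10S,13S)-2,13-diacetoxy-6-[(tert-butyldiphenylsilyl)oxy]-9-hydroxy-5-(trimethylsilyl)-5,6-secobriara-5(16),7,11(20)-trien-3-yn-19-oate (C9 and C17 epimers)
Product: 34 tert-butyl (1S,2R,7Z,10S,13S)-2,13-diacetoxy-6-[(tert-butyldiphenylsilyl)oxy]-9-oxo-5-(trimethylsilyl)-5,6-secobriara-5(16),7,11(20)-trien-3-yn-19-oate (C17 epimers)
Conditions: Dess–Martin periodinane, NaHCO3, CH2Cl2, 0 °C
Reagents that add atoms: none
Why: Dess–Martin oxidation converges both C9 epimers on one enone.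

Step 20
Reactants: 34 tert-butyl (1S,2R,7Z,10S,13S)-2,13-diacetoxy-6-[(tert-butyldiphenylsilyl)oxy]-9-oxo-5-(trimethylsilyl)-5,6-secobriara-5(16),7,11(20)-trien-3-yn-19-oate (C17 epimers)
Product: 35 tert-butyl (1S,2R,7Z,9S,10S,13S)-2,13-diacetoxy-6-[(tert-butyldiphenylsilyl)oxy]-9-hydroxy-5-(trimethylsilyl)-5,6-secobriara-5(16),7,11(20)-trien-3-yn-19-oate (C17 epimers)
Conditions: NaBH4, CeCl3·7H2O, MeOH, −78 °C
Reagents that add atoms: none
Why: Luche 1,2-reduction, in which hydride attacks the ketone anti to the quaternary C1 substituent on C10 (Felkin–Anh) and so gives the (9S)-alcohol with O9 anti to C11.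

Step 21
Reactants: 35 tert-butyl (1S,2R,7Z,9S,10S,13S)-2,13-diacetoxy-6-[(tert-butyldiphenylsilyl)oxy]-9-hydroxy-5-(trimethylsilyl)-5,6-secobriara-5(16),7,11(20)-trien-3-yn-19-oate (C17 epimers)
Product: 36 tert-butyl (1S,2R,7S,8R,9S,10S,13S)-2,13-diacetoxy-6-[(tert-butyldiphenylsilyl)oxy]-7,8-epoxy-9-hydroxy-5-(trimethylsilyl)-5,6-secobriara-5(16),11(20)-dien-3-yn-19-oate (C17 epimers)
Conditions: Ti(OiPr)4 (1 equiv), t-BuOOH, 4 Å molecular sieves, CH2Cl2, −20 °C
Reagents that add atoms: tert-butyl hydroperoxide CC(C)(C)OO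
Why: titanium-directed epoxidation touches only the alkene of the allylic alcohol, and A(1,3) strain between the C6 chain and the carbinol substituents puts the C9 hydrogen in the alkene plane so that oxygen is delivered to the face giving the threo epoxy alcohol (O8 syn to O9).

Step 22
Reactants: 36 tert-butyl (1S,2R,7S,8R,9S,10S,13S)-2,13-diacetoxy-6-[(tert-butyldiphenylsilyl)oxy]-7,8-epoxy-9-hydroxy-5-(trimethylsilyl)-5,6-secobriara-5(16),11(20)-dien-3-yn-19-oate (C17 epimers)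
Product: 37 (1S,2R,7R,8R,9S,10S,13S)-2,13-diacetoxy-6-[(tert-butyldiphenylsilyl)oxy]-8,9-dihydroxy-5-(trimethylsilyl)-5,6-secobriara-5(16),11(20)-dien-3-yn-19,7-olide (C17 epimers)
Conditions: BF3·OEt2 (0.3 equiv), CH2Cl2, −78 °C
Reagents that add atoms: none
Why: Lewis-acid activation lets the carbonyl oxygen of the tert-butyl ester open the epoxide at C7 with inversion through a five-membered transition state (the only epoxide carbon it can reach) with loss of isobutene, giving the cis-fused γ-lactone with the C8 hydroxyl retained.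

Step 23
Reactants: 37 (1S,2R,7R,8R,9S,10S,13S)-2,13-diacetoxy-6-[(tert-butyldiphenylsilyl)oxy]-8,9-dihydroxy-5-(trimethylsilyl)-5,6-secobriara-5(16),11(20)-dien-3-yn-19,7-olide (C17 epimers)
Product: 38 (1S,2R,7R,8R,9S,10S,13S)-2,9,13-triacetoxy-6-[(tert-butyldiphenylsilyl)oxy]-8-hydroxy-5-(trimethylsilyl)-5,6-secobriara-5(16),11(20)-dien-3-yn-19,7-olide (C17 epimers)
Conditions: Ac2O, DMAP, pyridine, 0 °C
Reagents that add atoms: acetic anhydride CC(=O)OC(C)=O
Why: acetylation of the secondary C9 hydroxyl leaves the hindered tertiary C8 hydroxyl free and blocks translactonisation to O9.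

Step 24
Reactants: 38 (1S,2R,7R,8R,9S,10S,13S)-2,9,13-triacetoxy-6-[(tert-butyldiphenylsilyl)oxy]-8-hydroxy-5-(trimethylsilyl)-5,6-secobriara-5(16),11(20)-dien-3-yn-19,7-olide (C17 epimers)
Product: 39 (1S,2R,7R,8R,9S,10S,13S,17R)-2,9,13-triacetoxy-6-[(tert-butyldiphenylsilyl)oxy]-8-hydroxy-5-(trimethylsilyl)-5,6-secobriara-5(16),11(20)-dien-3-yn-19,7-olide
Conditions: DBU (0.3 equiv), toluene, 40 °C
Reagents that add atoms: none
Why: base-mediated epimerisation through the lactone enolate (thermodynamic control) should move the C17 methyl to the face of the lactone cis to the C8 hydroxyl and away from the C9 substituent.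

Step 25
Reactants: 39 (1S,2R,7R,8R,9S,10S,13S,17R)-2,9,13-triacetoxy-6-[(tert-butyldiphenylsilyl)oxy]-8-hydroxy-5-(trimethylsilyl)-5,6-secobriara-5(16),11(20)-dien-3-yn-19,7-olide
Product: 40 (1S,2S,3Z,7R,8R,9S,10S,13S,17R)-2,9,13-triacetoxy-6-[(tert-butyldiphenylsilyl)oxy]-8-hydroxy-5-(trimethylsilyl)-5,6-secobriara-3,5(16),11(20)-trien-19,7-olide
Conditions: H2 (1 atm), Pd/CaCO3 poisoned with Pb(OAc)2, quinoline, EtOAc, rt
Reagents that add atoms: none
Why: Lindlar semihydrogenation adds hydrogen syn to the alkyne and gives the (3Z)-alkene of the diene.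

Step 26
Reactants: 40 (1S,2S,3Z,7R,8R,9S,10S,13S,17R)-2,9,13-triacetoxy-6-[(tert-butyldiphenylsilyl)oxy]-8-hydroxy-5-(trimethylsilyl)-5,6-secobriara-3,5(16),11(20)-trien-19,7-olide
Product: 41 (1S,2S,3Z,7R,8R,9S,10S,13S,17R)-2,9,13-triacetoxy-6-[(tert-butyldiphenylsilyl)oxy]-8-hydroxy-5-iodo-5,6-secobriara-3,5(16),11(20)-trien-19,7-olide
Conditions: N-iodosuccinimide, (CF3)2CHOH, 0 °C
Reagents that add atoms: N-iodosuccinimide O=C1CCC(=O)N1I
Why: ipso-iododesilylation of the alkenylsilane replaces silicon by iodine at C5 without moving the double bond.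

Step 27
Reactants: 41 (1S,2S,3Z,7R,8R,9S,10S,13S,17R)-2,9,13-triacetoxy-6-[(tert-butyldiphenylsilyl)oxy]-8-hydroxy-5-iodo-5,6-secobriara-3,5(16),11(20)-trien-19,7-olide
Product: 42 (1S,2S,3Z,7R,8R,9S,10S,13S,17R)-2,9,13-triacetoxy-6,8-dihydroxy-5-iodo-5,6-secobriara-3,5(16),11(20)-trien-19,7-olide
Conditions: HF·pyridine, pyridine, THF, 0 °C to rt
Reagents that add atoms: none
Why: fluoride cleavage of the primary silyl ether frees the C6 hydroxyl while the acetates, lactone and iododiene are inert.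

Step 28
Reactants: 42 (1S,2S,3Z,7R,8R,9S,10S,13S,17R)-2,9,13-triacetoxy-6,8-dihydroxy-5-iodo-5,6-secobriara-3,5(16),11(20)-trien-19,7-olide
Product: 43 (1S,2S,3Z,7S,8R,9S,10S,13S,17R)-2,9,13-triacetoxy-8-hydroxy-5-iodo-6-oxo-5,6-secobriara-3,5(16),11(20)-trien-19,7-olide
Conditions: Dess–Martin periodinane, NaHCO3, CH2Cl2, 0 °C
Reagents that add atoms: none
Why: Dess–Martin oxidation of the primary alcohol gives the C6 aldehyde, the tertiary C8 hydroxyl being inert.

Step 29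
Reactants: 43 (1S,2S,3Z,7S,8R,9S,10S,13S,17R)-2,9,13-triacetoxy-8-hydroxy-5-iodo-6-oxo-5,6-secobriara-3,5(16),11(20)-trien-19,7-olide
Product: 44 (1S,2S,3Z,6R,7R,8R,9S,10S,13S,17R)-2,9,13-triacetoxy-6,8-dihydroxybriara-3,5(16),11(20)-trien-19,7-olide
Conditions: CrCl2 (excess), NiCl2 (cat.), DMSO/THF, rt, slow addition at high dilution
Reagents that add atoms: none
Why: intramolecular Nozaki–Hiyama–Kishi reaction closes the ten-membered ring by addition of the C5 alkenylchromium to the C6 aldehyde, the (3Z)-alkene and the cis-fused lactone bringing the ends together, and Felkin–Anh approach anti to the C7–O bond should give the (6R)-alcohol.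

Step 30
Reactants: 44 (1S,2S,3Z,6R,7R,8R,9S,10S,13S,17R)-2,9,13-triacetoxy-6,8-dihydroxybriara-3,5(16),11(20)-trien-19,7-olide
Product: 45 (1S,2S,3Z,6S,7S,8R,9S,10S,13S,17R)-2,9,13-triacetoxy-6-chloro-8-hydroxybriara-3,5(16),11(20)-trien-19,7-olide (CNP0268873.2)
Conditions: PPh3, hexachloroacetone, CH2Cl2, −20 °C
Reagents that add atoms: hexachloroacetone ClC(Cl)(Cl)C(=O)C(Cl)(Cl)Cl
Why: Appel-type chlorination displaces the allylic alkoxyphosphonium by chloride with inversion and without allylic transposition to give the (6S)-chloride, while the tertiary C8 hydroxyl and the acetates do not react.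

**Compound list**

1 | but-2-yne-1,4-diol | OCC#CCO | starting material
2 | 4-[(4-methoxybenzyl)oxy]but-2-yn-1-ol | OCC#CCOCc1ccc(OC)cc1 | intermediate
3 | (Z)-3-iodo-4-[(4-methoxybenzyl)oxy]but-2-en-1-ol | I/C(COCc1ccc(OC)cc1)=C\CO | intermediate
4 | (Z)-tert-butyl({3-iodo-4-[(4-methoxybenzyl)oxy]but-2-en-1-yl}oxy)diphenylsilane | I/C(COCc1ccc(OC)cc1)=C\CO[Si](c1ccccc1)(c1ccccc1)C(C)(C)C | intermediate
5 | (R)-epichlorohydrin | ClC[C@H]1CO1 | starting material
6 | [(2E)-4-[(tert-butyldiphenylsilyl)oxy]-1-[(4-methoxybenzyl)oxy]but-2-en-2-yl]lithium | [Li]/C(COCc1ccc(OC)cc1)=C\CO[Si](c1ccccc1)(c1ccccc1)C(C)(C)C | intermediate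
7 | (2R,4E)-6-[(tert-butyldiphenylsilyl)oxy]-1-chloro-4-{[(4-methoxybenzyl)oxy]methyl}hex-4-en-2-ol | ClC[C@H](O)C/C(COCc1ccc(OC)cc1)=C\CO[Si](c1ccccc1)(c1ccccc1)C(C)(C)C | intermediate
8 | tert-butyl{[(2E)-3-{[(4-methoxybenzyl)oxy]methyl}-4-[(2R)-oxiran-2-yl]but-2-en-1-yl]oxy}diphenylsilane | C1O[C@@H]1C/C(COCc1ccc(OC)cc1)=C\CO[Si](c1ccccc1)(c1ccccc1)C(C)(C)C | intermediate
9 | propanoic acid | CCC(=O)O | starting material
10 | dilithium (4S,6E)-8-[(tert-butyldiphenylsilyl)oxy]-6-{[(4-methoxybenzyl)oxy]methyl}-2-methyl-4-oxidooct-6-enoate (C2 epimers) | [Li+].[Li+].CC(C(=O)[O-])C[C@H]([O-])C/C(COCc1ccc(OC)cc1)=C\CO[Si](c1ccccc1)(c1ccccc1)C(C)(C)C | intermediate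
11 | triethylsilyl (4S,6E)-8-[(tert-butyldiphenylsilyl)oxy]-6-{[(4-methoxybenzyl)oxy]methyl}-2-methyl-4-[(triethylsilyl)oxy]oct-6-enoate (C2 epimers) | CC(C(=O)O[Si](CC)(CC)CC)C[C@H](O[Si](CC)(CC)CC)C/C(COCc1ccc(OC)cc1)=C\CO[Si](c1ccccc1)(c1ccccc1)C(C)(C)C | intermediate
12 | (4S,6E)-8-[(tert-butyldiphenylsilyl)oxy]-6-{[(4-methoxybenzyl)oxy]methyl}-2-methyl-4-[(triethylsilyl)oxy]oct-6-enoic acid (C2 epimers) | CC(C(=O)O)C[C@H](O[Si](CC)(CC)CC)C/C(COCc1ccc(OC)cc1)=C\CO[Si](c1ccccc1)(c1ccccc1)C(C)(C)C | intermediate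
13 | (4S,6E)-8-[(tert-butyldiphenylsilyl)oxy]-6-(hydroxymethyl)-2-methyl-4-[(triethylsilyl)oxy]oct-6-enoic acid (C2 epimers) | CC(C(=O)O)C[C@H](O[Si](CC)(CC)CC)C/C(CO)=C\CO[Si](c1ccccc1)(c1ccccc1)C(C)(C)C | intermediate
14 | (5S,7E)-7-{2-[(tert-butyldiphenylsilyl)oxy]ethylidene}-3-methyl-5-[(triethylsilyl)oxy]oxocan-2-one (C3 epimers) | CC1C[C@H](O[Si](CC)(CC)CC)C/C(=C\CO[Si](c2ccccc2)(c2ccccc2)C(C)(C)C)COC1=O | intermediate
15 | (5R,7E)-7-{2-[(tert-butyldiphenylsilyl)oxy]ethylidene}-3-methyl-5-[(triethylsilyl)oxy]-2-[(trimethylsilyl)oxy]-5,6,7,8-tetrahydro-4H-oxocine (silyl ketene acetal of 14, C5 unchanged in space) | C/C1=C(\O[Si](C)(C)C)OC/C(=C/CO[Si](c2ccccc2)(c2ccccc2)C(C)(C)C)C[C@@H](O[Si](CC)(CC)CC)C1 | intermediate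
16 | trimethylsilyl (1S,2S,5R)-2-{[(tert-butyldiphenylsilyl)oxy]methyl}-1-methyl-3-methylidene-5-[(triethylsilyl)oxy]cyclohexane-1-carboxylate | C=C1C[C@@H](O[Si](CC)(CC)CC)C[C@](C)(C(=O)O[Si](C)(C)C)[C@H]1CO[Si](c2ccccc2)(c2ccccc2)C(C)(C)C | intermediate
17 | (1S,2S,5R)-2-{[(tert-butyldiphenylsilyl)oxy]methyl}-5-hydroxy-1-methyl-3-methylidenecyclohexane-1-carboxylic acid | C=C1C[C@@H](O)C[C@](C)(C(=O)O)[C@H]1CO[Si](c2ccccc2)(c2ccccc2)C(C)(C)C | intermediate
18 | (1S,2S,5S)-2-{[(tert-butyldiphenylsilyl)oxy]methyl}-1-methyl-3-methylidene-6-oxabicyclo[3.2.1]octan-7-one | C=C1C[C@H]2C[C@](C)(C(=O)O2)[C@H]1CO[Si](c3ccccc3)(c3ccccc3)C(C)(C)C | intermediate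
19 | (1-bromoethenyl)trimethylsilane | C=C(Br)[Si](C)(C)C | starting material
20 | ethynyltrimethylsilane | C#C[Si](C)(C)C | starting material
21 | trimethyl[3-(trimethylsilyl)but-3-en-1-yn-1-yl]silane | C=C(C#C[Si](C)(C)C)[Si](C)(C)C | intermediate
22 | [3-(trimethylsilyl)but-3-en-1-yn-1-yl]lithium | [Li]C#CC(=C)[Si](C)(C)C | intermediate
23 | 1-[(1S,2S,5S)-2-{[(tert-butyldiphenylsilyl)oxy]methyl}-5-hydroxy-1-methyl-3-methylidenecyclohexyl]-4-(trimethylsilyl)pent-4-en-2-yn-1-one | C=C1C[C@H](O)C[C@](C)(C(=O)C#CC(=C)[Si](C)(C)C)[C@H]1CO[Si](c2ccccc2)(c2ccccc2)C(C)(C)C | intermediate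
24 | (1R)-1-[(1S,2S,5S)-2-{[(tert-butyldiphenylsilyl)oxy]methyl}-5-hydroxy-1-methyl-3-methylidenecyclohexyl]-4-(trimethylsilyl)pent-4-en-2-yn-1-ol | C=C1C[C@H](O)C[C@](C)([C@@H](O)C#CC(=C)[Si](C)(C)C)[C@H]1CO[Si](c2ccccc2)(c2ccccc2)C(C)(C)C | intermediate
25 | (1R)-1-[(1S,2S,5S)-5-acetoxy-2-{[(tert-butyldiphenylsilyl)oxy]methyl}-1-methyl-3-methylidenecyclohexyl]-4-(trimethylsilyl)pent-4-en-2-yn-1-yl acetate | C=C1C[C@H](OC(C)=O)C[C@](C)([C@@H](OC(C)=O)C#CC(=C)[Si](C)(C)C)[C@H]1CO[Si](c2ccccc2)(c2ccccc2)C(C)(C)C | intermediate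
26 | (1R)-1-[(1S,2S,5S)-5-acetoxy-2-(hydroxymethyl)-1-methyl-3-methylidenecyclohexyl]-4-(trimethylsilyl)pent-4-en-2-yn-1-yl acetate | C=C1C[C@H](OC(C)=O)C[C@](C)([C@@H](OC(C)=O)C#CC(=C)[Si](C)(C)C)[C@H]1CO | intermediate
27 | (1R)-1-[(1S,2S,5S)-5-acetoxy-2-formyl-1-methyl-3-methylidenecyclohexyl]-4-(trimethylsilyl)pent-4-en-2-yn-1-yl acetate | C=C1C[C@H](OC(C)=O)C[C@](C)([C@@H](OC(C)=O)C#CC(=C)[Si](C)(C)C)[C@H]1C=O | intermediate
28 | (tert-butyldiphenylsilyloxy)acetaldehyde | O=CCO[Si](c1ccccc1)(c1ccccc1)C(C)(C)C | starting material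
29 | tert-butyl[(3,3-dibromoprop-2-en-1-yl)oxy]diphenylsilane | BrC(Br)=CCO[Si](c1ccccc1)(c1ccccc1)C(C)(C)C | intermediate
30 | tert-butyl 2-bromopropanoate (racemic) | CC(Br)C(=O)OC(C)(C)C | starting material
31 | bromo[1-(tert-butoxycarbonyl)ethyl]zinc (Reformatsky reagent) | CC([Zn]Br)C(=O)OC(C)(C)C | intermediate
32 | tert-butyl (3Z)-3-bromo-5-[(tert-butyldiphenylsilyl)oxy]-2-methylpent-3-enoate (racemic) | CC(C(=O)OC(C)(C)C)/C(Br)=C/CO[Si](c1ccccc1)(c1ccccc1)C(C)(C)C | intermediate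
33 | tert-butyl (1S,2R,7Z,10S,13S)-2,13-diacetoxy-6-[(tert-butyldiphenylsilyl)oxy]-9-hydroxy-5-(trimethylsilyl)-5,6-secobriara-5(16),7,11(20)-trien-3-yn-19-oate (C9 and C17 epimers) | C=C1C[C@H](OC(C)=O)C[C@](C)([C@@H](OC(C)=O)C#CC(=C)[Si](C)(C)C)[C@H]1C(O)/C(=C\CO[Si](c2ccccc2)(c2ccccc2)C(C)(C)C)C(C)C(=O)OC(C)(C)C | intermediate
34 | tert-butyl (1S,2R,7Z,10S,13S)-2,13-diacetoxy-6-[(tert-butyldiphenylsilyl)oxy]-9-oxo-5-(trimethylsilyl)-5,6-secobriara-5(16),7,11(20)-trien-3-yn-19-oate (C17 epimers) | C=C1C[C@H](OC(C)=O)C[C@](C)([C@@H](OC(C)=O)C#CC(=C)[Si](C)(C)C)[C@H]1C(=O)/C(=C\CO[Si](c2ccccc2)(c2ccccc2)C(C)(C)C)C(C)C(=O)OC(C)(C)C | intermediate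
35 | tert-butyl (1S,2R,7Z,9S,10S,13S)-2,13-diacetoxy-6-[(tert-butyldiphenylsilyl)oxy]-9-hydroxy-5-(trimethylsilyl)-5,6-secobriara-5(16),7,11(20)-trien-3-yn-19-oate (C17 epimers) | C=C1C[C@H](OC(C)=O)C[C@](C)([C@@H](OC(C)=O)C#CC(=C)[Si](C)(C)C)[C@H]1[C@H](O)/C(=C\CO[Si](c2ccccc2)(c2ccccc2)C(C)(C)C)C(C)C(=O)OC(C)(C)C | intermediate
36 | tert-butyl (1S,2R,7S,8R,9S,10S,13S)-2,13-diacetoxy-6-[(tert-butyldiphenylsilyl)oxy]-7,8-epoxy-9-hydroxy-5-(trimethylsilyl)-5,6-secobriara-5(16),11(20)-dien-3-yn-19-oate (C17 epimers) | C=C1C[C@H](OC(C)=O)C[C@](C)([C@@H](OC(C)=O)C#CC(=C)[Si](C)(C)C)[C@H]1[C@H](O)[C@@]3(C(C)C(=O)OC(C)(C)C)O[C@H]3CO[Si](c2ccccc2)(c2ccccc2)C(C)(C)C | intermediate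
37 | (1S,2R,7R,8R,9S,10S,13S)-2,13-diacetoxy-6-[(tert-butyldiphenylsilyl)oxy]-8,9-dihydroxy-5-(trimethylsilyl)-5,6-secobriara-5(16),11(20)-dien-3-yn-19,7-olide (C17 epimers) | C=C1C[C@H](OC(C)=O)C[C@](C)([C@@H](OC(C)=O)C#CC(=C)[Si](C)(C)C)[C@H]1[C@H](O)[C@]3(O)C(C)C(=O)O[C@@H]3CO[Si](c2ccccc2)(c2ccccc2)C(C)(C)C | intermediate
38 | (1S,2R,7R,8R,9S,10S,13S)-2,9,13-triacetoxy-6-[(tert-butyldiphenylsilyl)oxy]-8-hydroxy-5-(trimethylsilyl)-5,6-secobriara-5(16),11(20)-dien-3-yn-19,7-olide (C17 epimers) | C=C1C[C@H](OC(C)=O)C[C@](C)([C@@H](OC(C)=O)C#CC(=C)[Si](C)(C)C)[C@H]1[C@H](OC(C)=O)[C@]3(O)C(C)C(=O)O[C@@H]3CO[Si](c2ccccc2)(c2ccccc2)C(C)(C)C | intermediate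
39 | (1S,2R,7R,8R,9S,10S,13S,17R)-2,9,13-triacetoxy-6-[(tert-butyldiphenylsilyl)oxy]-8-hydroxy-5-(trimethylsilyl)-5,6-secobriara-5(16),11(20)-dien-3-yn-19,7-olide | C=C1C[C@H](OC(C)=O)C[C@](C)([C@@H](OC(C)=O)C#CC(=C)[Si](C)(C)C)[C@H]1[C@H](OC(C)=O)[C@]3(O)[C@@H](C)C(=O)O[C@@H]3CO[Si](c2ccccc2)(c2ccccc2)C(C)(C)C | intermediate
40 | (1S,2S,3Z,7R,8R,9S,10S,13S,17R)-2,9,13-triacetoxy-6-[(tert-butyldiphenylsilyl)oxy]-8-hydroxy-5-(trimethylsilyl)-5,6-secobriara-3,5(16),11(20)-trien-19,7-olide | C=C1C[C@H](OC(C)=O)C[C@](C)([C@@H](OC(C)=O)/C=C\C(=C)[Si](C)(C)C)[C@H]1[C@H](OC(C)=O)[C@]3(O)[C@@H](C)C(=O)O[C@@H]3CO[Si](c2ccccc2)(c2ccccc2)C(C)(C)C | intermediate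
41 | (1S,2S,3Z,7R,8R,9S,10S,13S,17R)-2,9,13-triacetoxy-6-[(tert-butyldiphenylsilyl)oxy]-8-hydroxy-5-iodo-5,6-secobriara-3,5(16),11(20)-trien-19,7-olide | C=C1C[C@H](OC(C)=O)C[C@](C)([C@@H](OC(C)=O)/C=C\C(=C)I)[C@H]1[C@H](OC(C)=O)[C@]3(O)[C@@H](C)C(=O)O[C@@H]3CO[Si](c2ccccc2)(c2ccccc2)C(C)(C)C | intermediate
42 | (1S,2S,3Z,7R,8R,9S,10S,13S,17R)-2,9,13-triacetoxy-6,8-dihydroxy-5-iodo-5,6-secobriara-3,5(16),11(20)-trien-19,7-olide | C=C1C[C@H](OC(C)=O)C[C@](C)([C@@H](OC(C)=O)/C=C\C(=C)I)[C@H]1[C@H](OC(C)=O)[C@]3(O)[C@@H](C)C(=O)O[C@@H]3CO | intermediate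
43 | (1S,2S,3Z,7S,8R,9S,10S,13S,17R)-2,9,13-triacetoxy-8-hydroxy-5-iodo-6-oxo-5,6-secobriara-3,5(16),11(20)-trien-19,7-olide | C=C1C[C@H](OC(C)=O)C[C@](C)([C@@H](OC(C)=O)/C=C\C(=C)I)[C@H]1[C@H](OC(C)=O)[C@]3(O)[C@@H](C)C(=O)O[C@@H]3C=O | intermediate
44 | (1S,2S,3Z,6R,7R,8R,9S,10S,13S,17R)-2,9,13-triacetoxy-6,8-dihydroxybriara-3,5(16),11(20)-trien-19,7-olide | C=C1C[C@H](OC(C)=O)C[C@]2(C)[C@@H](OC(C)=O)/C=C\C(=C)[C@@H](O)[C@H]3OC(=O)[C@H](C)[C@@]3(O)[C@@H](OC(C)=O)[C@@H]12 | intermediate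
45 | (1S,2S,3Z,6S,7S,8R,9S,10S,13S,17R)-2,9,13-triacetoxy-6-chloro-8-hydroxybriara-3,5(16),11(20)-trien-19,7-olide (CNP0268873.2) | C=C1C[C@H](OC(C)=O)C[C@]2(C)[C@@H](OC(C)=O)/C=C\C(=C)[C@H](Cl)[C@H]3OC(=O)[C@H](C)[C@@]3(O)[C@@H](OC(C)=O)[C@@H]12 | target

**Step count**

Total: 30 steps. Longest linear sequence: 27 steps (steps 1–9, 11–15 and 18–30, from but-2-yne-1,4-diol); steps 10 and 16–17 are side branches.

**Steps most likely to fail**

Step 8 (Proposed new method). Process at risk: the ketene acetal terminus may not reach C10 across the eight-membered ring, or the shift may pass through the boat array or over the other face, so that no rearrangement or the wrong C1/C10 pair results. Fallback with known chemistry (radical allyl-transfer cyclisation), setting out from 13 and returning at 17: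
- The acid of 13 is alkylated with 4-methoxybenzyl chloride and K2CO3 in DMF to give 4-methoxybenzyl ester F1.
- The allylic hydroxyl is exchanged with PhSSPh and PBu3 to give allylic phenyl sulfide F2.
- Deprotonation with LiN(iPr)2 at −78 °C and quenching with CBr4 gives α-bromo ester F3.
- Slow addition of Bu3SnH with AIBN in benzene at 80 °C generates the C1 radical, which adds 6-endo to C10 of the trisubstituted alkene and expels the phenylthiyl radical from C20 to give cyclohexane ester F4. The chair transition state with the C13 silyloxy group equatorial and the (E)-alkene should again pair methyl C15 with C9.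
- TFA and anisole in CH2Cl2 at 0 °C remove the 4-methoxybenzyl ester and the triethylsilyl ether and return hydroxy acid 17.

Step 29. Process at risk: poor facial selectivity in the addition of the dienylchromium to the C6 aldehyde during ring closure. Fallback, setting out from 43 and returning at 44: the crude product of the chromium-mediated closure, 44 together with its C6 epimer F5, is oxidised with Dess–Martin periodinane to the cross-conjugated dienone F6. F6 is then reduced with (R)-2-methyl-CBS-oxazaborolidine and BH3·SMe2 (Corey–Bakshi–Shibata reduction, the 1,1-disubstituted alkenyl group acting as the large substituent), so that C6 is set by the reagent and 44 is obtained.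

Step 22. Process at risk: ionisation of the activated epoxide at the tertiary C8–O bond (hydride shift from C9 or capture by an external nucleophile) instead of attack of the ester carbonyl at C7. Fallback, setting out from 36 and returning at 38:
- Ti(OiPr)4-mediated opening of the 2,3-epoxy alcohol with chloroacetic acid delivers the carboxylate to C7, the epoxide carbon remote from the hydroxyl, with inversion and gives chloroacetate diol F7.
- Acetylation of the C9 hydroxyl (Ac2O, DMAP, pyridine) gives C9 acetate F8.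
- Thiourea in EtOH removes the chloroacetate selectively to give C7 alcohol F9.
- TFA in CH2Cl2 at 0 °C cleaves the tert-butyl ester, and the acid lactonises onto O7 (O9 being blocked) to give 38.

**Further compounds**

F1 | step 8 | 4-methoxybenzyl (4S,6E)-8-[(tert-butyldiphenylsilyl)oxy]-6-(hydroxymethyl)-2-methyl-4-[(triethylsilyl)oxy]oct-6-enoate (C2 epimers) | CC(C(=O)OCc1ccc(OC)cc1)C[C@H](O[Si](CC)(CC)CC)C/C(CO)=C\CO[Si](c1ccccc1)(c1ccccc1)C(C)(C)C
F2 | step 8 | 4-methoxybenzyl (4S,6E)-8-[(tert-butyldiphenylsilyl)oxy]-2-methyl-6-[(phenylsulfanyl)methyl]-4-[(triethylsilyl)oxy]oct-6-enoate (C2 epimers) | CC(C(=O)OCc1ccc(OC)cc1)C[C@H](O[Si](CC)(CC)CC)C/C(CSc1ccccc1)=C\CO[Si](c1ccccc1)(c1ccccc1)C(C)(C)C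
F3 | step 8 | 4-methoxybenzyl (4R,6E)-2-bromo-8-[(tert-butyldiphenylsilyl)oxy]-2-methyl-6-[(phenylsulfanyl)methyl]-4-[(triethylsilyl)oxy]oct-6-enoate (C2 epimers; C4 unchanged in space) | CC(Br)(C(=O)OCc1ccc(OC)cc1)C[C@H](O[Si](CC)(CC)CC)C/C(CSc1ccccc1)=C\CO[Si](c1ccccc1)(c1ccccc1)C(C)(C)C
F4 | step 8 | 4-methoxybenzyl (1S,2S,5R)-2-{[(tert-butyldiphenylsilyl)oxy]methyl}-1-methyl-3-methylidene-5-[(triethylsilyl)oxy]cyclohexane-1-carboxylate | C=C1C[C@@H](O[Si](CC)(CC)CC)C[C@](C)(C(=O)OCc2ccc(OC)cc2)[C@H]1CO[Si](c2ccccc2)(c2ccccc2)C(C)(C)C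
F5 | step 29 | (1S,2S,3Z,6S,7R,8R,9S,10S,13S,17R)-2,9,13-triacetoxy-6,8-dihydroxybriara-3,5(16),11(20)-trien-19,7-olide (C6 epimer of 44) | C=C1C[C@H](OC(C)=O)C[C@]2(C)[C@@H](OC(C)=O)/C=C\C(=C)[C@H](O)[C@H]3OC(=O)[C@H](C)[C@@]3(O)[C@@H](OC(C)=O)[C@@H]12
F6 | step 29 | (1S,2S,3Z,7S,8R,9S,10S,13S,17R)-2,9,13-triacetoxy-8-hydroxy-6-oxobriara-3,5(16),11(20)-trien-19,7-olide | C=C1C[C@H](OC(C)=O)C[C@]2(C)[C@@H](OC(C)=O)/C=C\C(=C)C(=O)[C@H]3OC(=O)[C@H](C)[C@@]3(O)[C@@H](OC(C)=O)[C@@H]12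
F7 | step 22 | tert-butyl 2,13-diacetoxy-6-[(tert-butyldiphenylsilyl)oxy]-7-(chloroacetoxy)-8,9-dihydroxy-5-(trimethylsilyl)-5,6-secobriara-5(16),11(20)-dien-3-yn-19-oate (C7 inverted relative to 36, other centres as in 36, C17 epimers) | C=C1C[C@H](OC(C)=O)C[C@](C)([C@@H](OC(C)=O)C#CC(=C)[Si](C)(C)C)[C@H]1[C@H](O)[C@](O)(C(C)C(=O)OC(C)(C)C)[C@H](OC(=O)CCl)CO[Si](c2ccccc2)(c2ccccc2)C(C)(C)C
F8 | step 22 | tert-butyl 2,9,13-triacetoxy-6-[(tert-butyldiphenylsilyl)oxy]-7-(chloroacetoxy)-8-hydroxy-5-(trimethylsilyl)-5,6-secobriara-5(16),11(20)-dien-3-yn-19-oate (centres as in F7, C17 epimers) | C=C1C[C@H](OC(C)=O)C[C@](C)([C@@H](OC(C)=O)C#CC(=C)[Si](C)(C)C)[C@H]1[C@H](OC(C)=O)[C@](O)(C(C)C(=O)OC(C)(C)C)[C@H](OC(=O)CCl)CO[Si](c2ccccc2)(c2ccccc2)C(C)(C)C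
F9 | step 22 | tert-butyl 2,9,13-triacetoxy-6-[(tert-butyldiphenylsilyl)oxy]-7,8-dihydroxy-5-(trimethylsilyl)-5,6-secobriara-5(16),11(20)-dien-3-yn-19-oate (centres as in F7, C17 epimers) | C=C1C[C@H](OC(C)=O)C[C@](C)([C@@H](OC(C)=O)C#CC(=C)[Si](C)(C)C)[C@H]1[C@H](OC(C)=O)[C@](O)(C(C)C(=O)OC(C)(C)C)[C@H](O)CO[Si](c2ccccc2)(c2ccccc2)C(C)(C)C
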